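**Assumptions:** The target is the trans-(1S,2R) 1-aryl-1,2-dihydronaphthalene with free phenols, as drawn. Allyl ethers are used as phenol protecting groups because they survive base, hydride and Lewis acid, and come off under neutral Pd(0) without touching the styrenyl alkene.

## Retrosynthesis
- Target ← Pd(0) deallylation ← diallyl ether diol ← LiAlH4 reduction of an imide/enoate ester.
- The only new carbocycle, the dihydronaphthalene, is formed in a single step: an intramolecular Friedel–Crafts cyclisation of the benzylic cation from an aldol carbinol onto the isovanillyl ring, para to its O-allyl group.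
- The C2 stereocentre is set by an Evans aldol of a Stobbe-derived imide with O-allylvanillin. C1 is set trans to C2 during the cyclisation.
- The (E)-Stobbe half-ester (from O-allylisovanillin and dimethyl succinate) already has the aryl group cis to the CH2 carbon, which is the geometry ring closure needs.

## Route

**Step 1**
Reactants: 1 isovanillin; 2 allyl bromide
Product: 3 3-(allyloxy)-4-methoxybenzaldehyde
Conditions: K2CO3, DMF, 60 °C
Reagents that add atoms: allyl bromide, C=CCBr (compound 2)
Why: Williamson O-alkylation of the only phenol protects it.

**Step 2**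
Reactants: 4 vanillin; 2 allyl bromide
Product: 5 4-(allyloxy)-3-methoxybenzaldehyde
Conditions: K2CO3, DMF, 60 °C
Reagents that add atoms: allyl bromide, C=CCBr (compound 2)
Why: Same Williamson O-allylation, this time for the pendant aryl ring.

**Step 3**
Reactants: 3; 6 dimethyl succinate
Product: 7 (E)-4-aryl-3-(methoxycarbonyl)but-3-enoic acid (Ar = 3-allyloxy-4-methoxyphenyl)
Conditions: KOtBu, tBuOH, reflux; then aq. HCl
Reagents that add atoms: none beyond the reactants (dimethyl succinate, COC(=O)CCC(=O)OC, compound 6)
Why: Stobbe condensation (aldol, lactonisation, E1cB ring opening) gives the E-alkene. The aryl group is trans to CO2Me and cis to CH2CO2H, as needed for the later 6-ring closure.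

**Step 4**
Reactants: 7; 8 4-benzyloxazolidin-2-one, using the enantiomer that gives (2S)-10 in step 5
Product: 9 N-acyl imide, 4-benzyl-3-[(E)-3-(methoxycarbonyl)-4-arylbut-3-enoyl]oxazolidin-2-one
Conditions: (i) PivCl, Et3N, THF, −20 °C; (ii) lithiated 8 (n-BuLi, THF, −78 °C), then warm to 0 °C
Reagents that add atoms: none beyond reactant 8
Why: The mixed anhydride is attacked at the less hindered carbonyl, installing the chiral auxiliary on the CH2CO carbonyl only.

**Step 5**
Reactants: 9; 5
Product: 10 syn-aldol adduct, methyl (E)-2-[(acyl)-CH(OH)Ar']… (2S, carbinol S)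
Conditions: Bu2BOTf, iPr2NEt, CH2Cl2, 0 then −78 °C; add 5, −78 to 0 °C; pH 7 buffer, MeOH/H2O2
Reagents that add atoms: none beyond reactant 5
Why: Evans boron Z-enolate aldol. The benzyl auxiliary sets the α-carbon, which becomes C2, as (2S) in this intermediate, i.e. R after cyclisation. The carbinol stereocentre is destroyed in the next step, so only C2 matters.

**Step 6**
Reactants: 10
Product: 11 trans-(1S,2R)-1,2-dihydronaphthalene imide ester
Conditions: BF3·OEt2, CH2Cl2, −40 to 0 °C
Reagents that add atoms: none (loss of H2O)
Why: Ionisation gives a 4-allyloxy-3-methoxybenzhydryl cation, a Friedel–Crafts alkylation closes the ring at the position para to the 3-O-allyl group of the other ring, and this position is ortho to the vinyl group. C1 is set by 1,2-induction from C2, with the aryl trans to the acyl group (pseudo-diaxial). The C3=C4 alkene geometry is fixed by the ring, and the low temperature avoids epimerisation at C2.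

**Step 7**
Reactants: 11
Product: 12 (1S,2R)-diol, 6-allyloxy-1-(4-allyloxy-3-methoxyphenyl)-7-methoxy-2,3-bis(hydroxymethyl)-1,2-dihydronaphthalene
Conditions: LiAlH4, THF, −78 to 0 °C; Rochelle salt workup
Reagents that add atoms: none (hydride only)
Why: Hydride reduces the imide (releasing the auxiliary) and the α-substituted enoate (1,2-reduction) to the two CH2OH groups. No stereocentre is touched, and the allyl ethers and alkene survive.

**Step 8**
Reactants: 12
Product: 13 target
Conditions: Pd(PPh3)4 (5 mol%), K2CO3, MeOH, rt
Reagents that add atoms: none (the allyl groups are transferred to MeOH)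
Why: Pd(0)-catalysed π-allyl deallylation of aryl allyl ethers is chemoselective. The free primary alcohols, the trisubstituted alkene and the stereocentres are untouched.

## Compound list
1 | isovanillin | COc1ccc(C=O)cc1O | starting material
2 | allyl bromide | C=CCBr | starting material
3 | 3-(allyloxy)-4-methoxybenzaldehyde | COc1ccc(C=O)cc1OCC=C | intermediate
4 | vanillin | COc1cc(C=O)ccc1O | starting material
5 | 4-(allyloxy)-3-methoxybenzaldehyde | COc1cc(C=O)ccc1OCC=C | intermediate
6 | dimethyl succinate | COC(=O)CCC(=O)OC | starting material
7 | (E)-Stobbe half-ester | COC(=O)/C(=C/c1ccc(OC)c(OCC=C)c1)CC(=O)O | intermediate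
8 | 4-benzyloxazolidin-2-one (one enantiomer; hand of the auxiliary not drawn in 8–11) | O=C1NC(Cc2ccccc2)CO1 | starting material
9 | Stobbe imide | COC(=O)/C(=C/c1ccc(OC)c(OCC=C)c1)CC(=O)N1C(=O)OCC1Cc1ccccc1 | intermediate
10 | Evans syn-aldol adduct | COC(=O)/C(=C/c1ccc(OC)c(OCC=C)c1)[C@H](C(=O)N1C(=O)OCC1Cc1ccccc1)[C@H](O)c1ccc(OCC=C)c(OC)c1 | intermediate
11 | trans-1,2-dihydronaphthalene imide ester | COC(=O)C1=Cc2cc(OCC=C)c(OC)cc2[C@H](c2ccc(OCC=C)c(OC)c2)[C@H]1C(=O)N1C(=O)OCC1Cc1ccccc1 | intermediate
12 | diallyl ether diol | OCC1=Cc2cc(OCC=C)c(OC)cc2[C@H](c2ccc(OCC=C)c(OC)c2)[C@H]1CO | intermediate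
13 | target (1S,2R) | COc1cc([C@H]2c3cc(O)c(OC)cc3C=C(CO)[C@@H]2CO)ccc1O | target

## Totals
- Total steps: 8.
- Longest linear sequence: 7 (1 → 3 → 7 → 9 → 10 → 11 → 12 → 13).

## Three steps most likely to fail
1. **Step 6 (Friedel–Crafts cyclisation).** Risks are elimination to a triene, cleavage of the allyl ethers, or epimerisation at the doubly activated C2–H.
   - Fallback: re-sequence so the cyclisation is done on a bis-silyl-protected diol (reduce, silylate, then cyclise with a Lewis acid), so no acidic α-C–H remains.
2. **Step 5 (Evans aldol on the vinylogous imide).** The enolate could isomerise the alkene or react at the γ-position, and the diastereoselectivity is uncertain.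
   - Fallback: drop the auxiliary, do a racemic LDA aldol on the dimethyl ester, and carry the racemate through to diol 12. Resolve 12 by preparative chiral HPLC or by diastereomeric camphanates before deallylation.
3. **Step 7 (LiAlH4 reduction).** Conjugate reduction of the enoate or epimerisation at C2 could occur.
   - Fallback: use a two-stage sequence, LiBH4/MeOH for the imide to give the alcohol and release the auxiliary, then DIBAL-H for the enoate to the allylic alcohol.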